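The target is treated as a halimane: ring A is C1–C5/C10 with the C1=C10 alkene and the quaternary ester carbon C4, ring B is C5–C10. Each alkene carbon carries one ring A σ-bond beside it (C1–C2, C10–C5) and C5–C10 is also the ring fusion, which is the pattern left by an alkyne dienophile. The route therefore rests on one rhodium-catalysed intramolecular [4+2] cycloaddition of an acyclic dienyne, a 2-(methoxycarbonyl)diene (C2–C5) tethered through C6–C9 to a terminal alkyne on quaternary C9, which closes rings A and B together and sets C5. C8 and C9 come from an enantioselective Ireland–Claisen rearrangement; C4 is quaternised afterwards and the side chain is appended last.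

Key step: step 9

Remark on numbering: the halimane atom numbers of the target (C1–C10 ring carbons, C11–C16 side chain) are kept for all intermediates.

Assumption: the sense of induction of the chiral diazaborolidine (step 2) is assigned by analogy; if it proves opposite, the antipodal controller is used without other change.

Step 1
Reactants: 1 (Z)-3-methylpent-2-en-4-yn-1-ol; 2 propanoyl chloride
Product: 3 (Z)-3-methylpent-2-en-4-yn-1-yl propanoate
Conditions: Et3N, DMAP (cat.), CH2Cl2, 0 °C → rt
Reagents that add atoms: none
Why: DMAP-catalysed acylation of a primary allylic alcohol by an acid chloride (nucleophilic acyl substitution); the Z-alkene and the terminal alkyne are inert and no stereocentre is involved.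

Step 2
Reactants: 3 (Z)-3-methylpent-2-en-4-yn-1-yl propanoate
Product: 6 (2S,3S)-3-ethynyl-2,3-dimethylpent-4-enoic acid, via boron ketene acetal 4 (not isolated), via acyloxyborane 5 (not isolated)
Conditions: (4S,5S)-2-bromo-4,5-diphenyl-1,3-bis[3,5-bis(trifluoromethyl)phenylsulfonyl]-1,3,2-diazaborolidine (made in the flask from the (S,S)-bis-sulfonamide and BBr3), i-Pr2NEt, CH2Cl2, −78 °C, then −20 → 4 °C; aqueous work-up
Reagents that add atoms: none
Why: Enantioselective Ireland–Claisen rearrangement through a chiral boron ketene acetal: amine/CH2Cl2 enolisation with this reagent class gives the enolate with CH3 cis to O–B, and the chair transition state then holds the C8 methyl and the C9 methyl (the E substituent of the Z-alkene) equatorial and the ethynyl group axial, so C8 and C9 are set together (relative configuration by the chair, absolute configuration by the diazaborolidine).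

Step 3
Reactants: 6 (2S,3S)-3-ethynyl-2,3-dimethylpent-4-enoic acid
Product: 7 (2S,3S)-3-ethynyl-2,3-dimethylpent-4-en-1-ol
Conditions: LiAlH4, Et2O, 0 °C → rt
Reagents that add atoms: none
Why: Hydride reduction of the carboxylic acid to the primary alcohol; the isolated alkene and alkyne are not reduced and the carboxylate-stage α-centre C8 is not epimerised.

Step 4
Reactants: 7 (2S,3S)-3-ethynyl-2,3-dimethylpent-4-en-1-ol
Product: 8 (3S,4S)-3-ethynyl-5-iodo-3,4-dimethylpent-1-ene
Conditions: I2, PPh3, imidazole, CH2Cl2, 0 °C → rt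
Reagents that add atoms: iodine, [I][I]
Why: Appel-type iodination, in which iodide displaces the oxyphosphonium group by SN2 at the primary carbon C7, remote from both stereocentres.

Step 5
Reactants: 8 (3S,4S)-3-ethynyl-5-iodo-3,4-dimethylpent-1-ene
Product: 10 (4R,5S)-5-ethynyl-4,5-dimethylhept-6-enal, via hydrazone 9 (not isolated)
Conditions: acetaldehyde N,N-dimethylhydrazone (2.5 equiv), LiN(i-Pr)2, THF, 0 °C; then 8, DMPU, −78 °C → rt; then aq. oxalic acid, Et2O, rt
Reagents that add atoms: acetaldehyde N,N-dimethylhydrazone, CC=NN(C)C; water, O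
Why: Azaenolate alkylation (hydrazone method for two-carbon aldehyde homologation): the lithiated hydrazone, in excess because the alkyne C–H consumes one equivalent, displaces the primary iodide by SN2 to add C6 and C5, and mild aqueous acid then unmasks the aldehyde without touching a stereocentre.

Step 6
Reactants: 10 (4R,5S)-5-ethynyl-4,5-dimethylhept-6-enal
Product: 11 (5R,6S)-1,1-dibromo-6-ethynyl-5,6-dimethylocta-1,7-diene
Conditions: CBr4, PPh3, CH2Cl2, 0 °C
Reagents that add atoms: carbon tetrabromide, BrC(Br)(Br)Br
Why: Ramirez dibromo-olefination (first stage of the Corey–Fuchs sequence), a Wittig reaction of the aldehyde with Ph3P=CBr2 formed in the flask, which installs C4.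

Step 7
Reactants: 11 (5R,6S)-1,1-dibromo-6-ethynyl-5,6-dimethylocta-1,7-diene
Product: 12 (3Z,7R,8S)-3-bromo-8-ethynyl-7,8-dimethyldeca-1,3,9-triene
Conditions: Bu3SnCH=CH2, Pd2(dba)3 (2.5 mol %), tri(2-furyl)phosphine (15 mol %), toluene, 90 °C
Reagents that add atoms: tributyl(vinyl)stannane, C=C[Sn](CCCC)(CCCC)CCCC
Why: Stille coupling of a 1,1-dibromoalkene, in which zerovalent palladium adds first to the less hindered C–Br bond trans to the alkyl chain, so the vinyl group (C3=C2) ends up trans to C6 and the cis bromide is kept.

Step 8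
Reactants: 12 (3Z,7R,8S)-3-bromo-8-ethynyl-7,8-dimethyldeca-1,3,9-triene
Product: 13 methyl (2Z,6R,7S)-2-ethenyl-7-ethynyl-6,7-dimethylnona-2,8-dienoate
Conditions: CO (1 atm), MeOH, Et3N, Pd(PPh3)4 (5 mol %), DMF, 60 °C
Reagents that add atoms: carbon monoxide, [C-]#[O+]; methanol, CO
Why: Palladium-catalysed methoxycarbonylation of the alkenyl bromide (oxidative addition, CO insertion, methanolysis) with retention of alkene geometry, which puts the ester cis to C6 and so the tether on the outside of the diene.

Step 9
Reactants: 13 methyl (2Z,6R,7S)-2-ethenyl-7-ethynyl-6,7-dimethylnona-2,8-dienoate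
Product: 14 methyl (5S,6R,8aR)-5-ethenyl-5,6-dimethyl-3,5,6,7,8,8a-hexahydronaphthalene-1-carboxylate
Conditions: [Rh(cod)2]SbF6 (5 mol %), Me-DuPHOS (5.5 mol %, whichever enantiomer leads to the 8aR product), ClCH2CH2Cl, 25 → 50 °C
Reagents that add atoms: none
Why: Cationic monovalent rhodium binds the s-cis diene and the alkyne and joins C5 to C10 by oxidative cyclisation, and allyl–alkenyl reductive elimination from the rhodacycle then forms C1–C2, so both bonds arise in one catalytic event. The closest known reaction type is the rhodium-catalysed intramolecular diene–alkyne [4+2] cycloaddition (a metal-mediated Diels–Alder reaction), which is also known in ligand-controlled enantioselective form. Ring A closes as the six-membered ring of the [4+2] (4π + 2π, both new bonds lie in it) and ring B closes in the same event as a fused six-membered ring over the four-carbon tether C6–C9 (type 1 intramolecular mode, bond C5–C10). The only new stereocentre, C5, depends on which chair-like arrangement of the tether reacts: the wanted one has the C8 methyl equatorial, the C9 methyl axial and the C9 vinyl equatorial, but the quaternary C9 makes the substrate bias small, so the chiral bisphosphine is relied on to select the diene face (catalyst control over a weak substrate preference). The step needs the tether on the outside of the s-cis diene (secured by the 2Z enoate geometry from steps 7 and 8) and reaction of the diene with the alkyne and not with the C9 vinyl group or a second alkyne (secured by the four-atom tether, the 1,4-enyne spacing and the hindered quaternary C9); no endo/exo issue arises because the dienophile is an alkyne, which also delivers C1 as CH and leaves C3=C4 as the enoate needed in step 10.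

Step 10
Reactants: 14 methyl (5S,6R,8aR)-5-ethenyl-5,6-dimethyl-3,5,6,7,8,8a-hexahydronaphthalene-1-carboxylate
Product: 16 methyl (1S,5S,6R,8aR)-5-ethenyl-1,5,6-trimethyl-1,2,3,5,6,7,8,8a-octahydronaphthalene-1-carboxylate, via lithium enolate 15 (not isolated)
Conditions: LiBH(s-Bu)3, THF, −78 °C; then CH3I, DMPU, −78 → 0 °C
Reagents that add atoms: iodomethane, CI
Why: Reductive alkylation of an enoate: conjugate (1,4) hydride addition at C3 gives the ester enolate, and CH3I then attacks C4 from the face of the small C5–H, anti to the C6 methylene (equatorial attack on the exocyclic enolate), so the new methyl is cis to H5 and the ester takes the opposite face.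

Step 11
Reactants: 17 but-2-yn-1-ol
Product: 19 (E)-3-iodobut-2-en-1-ol, via alkenylzirconocene 18 (not isolated)
Conditions: Cp2Zr(H)Cl (2.2 equiv), THF, rt; then I2, 0 °C
Reagents that add atoms: iodine, [I][I]
Why: syn-Hydrozirconation of the internal alkyne (first equivalent forms the alkoxide) places zirconium on C3 beside the smaller methyl group under equilibrating excess reagent, and iodinolysis with retention gives the E-alkenyl iodide.

Step 12
Reactants: 16 methyl (1S,5S,6R,8aR)-5-ethenyl-1,5,6-trimethyl-1,2,3,5,6,7,8,8a-octahydronaphthalene-1-carboxylate; 19 (E)-3-iodobut-2-en-1-ol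
Product: 21 methyl (1S,5S,6R,8aR)-5-[(3E)-5-hydroxy-3-methylpent-3-en-1-yl]-1,5,6-trimethyl-1,2,3,5,6,7,8,8a-octahydronaphthalene-1-carboxylate, via alkylborane 20 (not isolated)
Conditions: 9-borabicyclo[3.3.1]nonane (9-BBN-H), THF, 0 °C → rt; then 19, PdCl2(dppf) (5 mol %), AsPh3, K3PO4 (aq), DMF, rt
Reagents that add atoms: none
Why: Anti-Markovnikov hydroboration of the monosubstituted vinyl group (the trisubstituted C1=C10 alkene and the hindered ester do not react) followed by B-alkyl Suzuki–Miyaura coupling, which forms C12–C13 with retention of the E geometry of the alkenyl iodide.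

Step 13
Reactants: 21 methyl (1S,5S,6R,8aR)-5-[(3E)-5-hydroxy-3-methylpent-3-en-1-yl]-1,5,6-trimethyl-1,2,3,5,6,7,8,8a-octahydronaphthalene-1-carboxylate
Product: 22 methyl (1S,5S,6R,8aR)-5-[(3E)-5-acetoxy-3-methylpent-3-en-1-yl]-1,5,6-trimethyl-1,2,3,5,6,7,8,8a-octahydronaphthalene-1-carboxylate (CNP0209995.1)
Conditions: Ac2O, pyridine, DMAP (cat.), CH2Cl2, rt
Reagents that add atoms: acetic anhydride, CC(=O)OC(C)=O
Why: DMAP-catalysed acetylation of the primary allylic alcohol (acyl transfer); the hindered methyl ester and both alkenes are unaffected.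

Compound list

1 | (Z)-3-methylpent-2-en-4-yn-1-ol | C#C/C(C)=C\CO | starting material
2 | propanoyl chloride | CCC(=O)Cl | starting material
3 | (Z)-3-methylpent-2-en-4-yn-1-yl propanoate | CCC(=O)OC/C=C(C)\C#C | intermediate
4 | boron ketene acetal of 3, O-bound to the (4S,5S)-4,5-diphenyl-1,3-bis[3,5-bis(trifluoromethyl)phenylsulfonyl]-1,3,2-diazaborolidin-2-yl group, CH3 cis to O–B | C/C=C(\OB1N(S(=O)(=O)c2cc(C(F)(F)F)cc(C(F)(F)F)c2)[C@@H](c2ccccc2)[C@H](c2ccccc2)N1S(=O)(=O)c1cc(C(F)(F)F)cc(C(F)(F)F)c1)OC/C=C(C)\C#C | intermediate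
5 | acyloxyborane: the same diazaborolidin-2-yl ester of (2S,3S)-3-ethynyl-2,3-dimethylpent-4-enoic acid | O=C(OB1N(S(=O)(=O)c2cc(C(F)(F)F)cc(C(F)(F)F)c2)[C@@H](c2ccccc2)[C@H](c2ccccc2)N1S(=O)(=O)c1cc(C(F)(F)F)cc(C(F)(F)F)c1)[C@@H](C)[C@](C#C)(C)C=C | intermediate
6 | (2S,3S)-3-ethynyl-2,3-dimethylpent-4-enoic acid | OC(=O)[C@@H](C)[C@](C#C)(C)C=C | intermediate
7 | (2S,3S)-3-ethynyl-2,3-dimethylpent-4-en-1-ol | OC[C@@H](C)[C@](C#C)(C)C=C | intermediate
8 | (3S,4S)-3-ethynyl-5-iodo-3,4-dimethylpent-1-ene | IC[C@@H](C)[C@](C#C)(C)C=C | intermediate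
9 | (E)-N,N-dimethylhydrazone of (4R,5S)-5-ethynyl-4,5-dimethylhept-6-enal | CN(C)/N=C/CC[C@@H](C)[C@](C#C)(C)C=C | intermediate
10 | (4R,5S)-5-ethynyl-4,5-dimethylhept-6-enal | O=CCC[C@@H](C)[C@](C#C)(C)C=C | intermediate
11 | (5R,6S)-1,1-dibromo-6-ethynyl-5,6-dimethylocta-1,7-diene | BrC(Br)=CCC[C@@H](C)[C@](C#C)(C)C=C | intermediate
12 | (3Z,7R,8S)-3-bromo-8-ethynyl-7,8-dimethyldeca-1,3,9-triene | C=C/C(Br)=C/CC[C@@H](C)[C@](C#C)(C)C=C | intermediate
13 | methyl (2Z,6R,7S)-2-ethenyl-7-ethynyl-6,7-dimethylnona-2,8-dienoate | C=C/C(C(=O)OC)=C/CC[C@@H](C)[C@](C#C)(C)C=C | intermediate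
14 | methyl (5S,6R,8aR)-5-ethenyl-5,6-dimethyl-3,5,6,7,8,8a-hexahydronaphthalene-1-carboxylate | COC(=O)C1=CCC=C2[C@H]1CC[C@@H](C)[C@]2(C)C=C | intermediate
15 | lithium ester enolate formed from 14 by hydride addition at C3 | [Li]OC(OC)=C1CCC=C2[C@H]1CC[C@@H](C)[C@]2(C)C=C | intermediate
16 | methyl (1S,5S,6R,8aR)-5-ethenyl-1,5,6-trimethyl-1,2,3,5,6,7,8,8a-octahydronaphthalene-1-carboxylate | COC(=O)[C@@]1(C)CCC=C2[C@H]1CC[C@@H](C)[C@]2(C)C=C | intermediate
17 | but-2-yn-1-ol | CC#CCO | starting material
18 | (E)-alkenylzirconocene chloride of but-2-yn-1-ol, zirconium on C3, oxygen bound to a second Cp2ZrCl unit | C/C(=C\CO[Zr](Cl)(C1C=CC=C1)C1C=CC=C1)[Zr](Cl)(C1C=CC=C1)C1C=CC=C1 | intermediate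
19 | (E)-3-iodobut-2-en-1-ol | C/C(I)=C\CO | intermediate
20 | B-alkyl-9-borabicyclo[3.3.1]nonane from 16, boron on C12 | COC(=O)[C@@]1(C)CCC=C2[C@H]1CC[C@@H](C)[C@]2(C)CCB1C2CCCC1CCC2 | intermediate
21 | methyl (1S,5S,6R,8aR)-5-[(3E)-5-hydroxy-3-methylpent-3-en-1-yl]-1,5,6-trimethyl-1,2,3,5,6,7,8,8a-octahydronaphthalene-1-carboxylate | COC(=O)[C@@]1(C)CCC=C2[C@H]1CC[C@@H](C)[C@]2(C)CC/C(C)=C/CO | intermediate
22 | methyl (1S,5S,6R,8aR)-5-[(3E)-5-acetoxy-3-methylpent-3-en-1-yl]-1,5,6-trimethyl-1,2,3,5,6,7,8,8a-octahydronaphthalene-1-carboxylate | COC(=O)[C@@]1(C)CCC=C2[C@H]1CC[C@@H](C)[C@]2(C)CC/C(C)=C/COC(C)=O | target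

Total step count: 13. Longest linear sequence: 12 steps (steps 1–10, 12 and 13; step 11 is a one-step side branch).

Steps most likely to fail

Step 9 (key step). The catalyst may fail to override the small substrate bias, giving poor facial selectivity at C5, and the free terminal alkyne may oligomerise on the cationic metal instead of cyclising. The fallback sets out from 13 and returns at 14. The alkyne C–H is capped (Me3SiOTf, Et3N, Zn(OTf)2 cat., CH2Cl2) to give the C-silylated dienyne F1. Zerovalent nickel catalysis (Ni(cod)2, tris(2-biphenylyl) phosphite, THF, 25–60 °C), the known intramolecular [4+2] of silylalkynes with dienes, should then give the silylated cycloadduct F2. In F2 the bulky silyl group on C1 lies beside the equatorial C9 substituent and is expected to favour the chair that places the flat vinyl group, not the methyl group, there, which is the wanted C5 epimer. Protodesilylation (CF3CO2H, CH2Cl2, 0 °C; ipso protonation at C1 and loss of silicon from the β-silyl cation) returns 14.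

Step 10. 1,2-Reduction of the ester or deprotonation at the doubly allylic C2 may compete with conjugate hydride delivery, and the boron-bound enolate may methylate sluggishly or with poor facial selectivity. The fallback sets out from 14 and returns at 16. Single-electron conjugate reduction with Mg in MeOH should give the saturated ester F3 as a mixture of C4 epimers, which is of no consequence because C4 is then re-enolised. LiN(i-Pr)2 (THF, −78 °C) generates the free lithium enolate 15, which is methylated (CH3I, DMPU) to 16.

Step 8. Oxidative addition into the hindered C–Br bond cis to the chain may be slow, so that insertion of the tethered alkyne into the acylpalladium species or thermal dimerisation of the product diene ester competes. The fallback sets out from 10 and returns at 13, replacing steps 6–8. Horner–Wadsworth–Emmons olefination of 10 uses methyl 2-bromo-2-[bis(2,2,2-trifluoroethoxy)phosphoryl]acetate F4, made by bromination of commercial methyl bis(2,2,2-trifluoroethyl)phosphonoacetate (conditions: KN(SiMe3)2, 18-crown-6, THF, −78 °C). This reagent type is known to place the ester cis to the aldehyde chain and should give the bromoenoate F5. Stille coupling of F5 with Bu3SnCH=CH2 (Pd2(dba)3, AsPh3, DMF) with retention returns 13.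

Further compounds

F1 | step 9 | methyl (2Z,6R,7S)-2-ethenyl-6,7-dimethyl-7-[(trimethylsilyl)ethynyl]nona-2,8-dienoate | C=C/C(C(=O)OC)=C/CC[C@@H](C)[C@](C#C[Si](C)(C)C)(C)C=C
F2 | step 9 | 4-(trimethylsilyl) derivative of 14 (silicon on C1 in halimane numbering, ring stereocentres as in 14) | COC(=O)C1=CCC([Si](C)(C)C)=C2[C@H]1CC[C@@H](C)[C@]2(C)C=C
F3 | step 10 | methyl 5-ethenyl-5,6-dimethyl-1,2,3,5,6,7,8,8a-octahydronaphthalene-1-carboxylate (C5, C8 and C9 as in 14, both C4 epimers) | COC(=O)C1CCC=C2[C@H]1CC[C@@H](C)[C@]2(C)C=C
F4 | step 8 | methyl 2-bromo-2-[bis(2,2,2-trifluoroethoxy)phosphoryl]acetate | COC(=O)C(Br)P(=O)(OCC(F)(F)F)OCC(F)(F)F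
F5 | step 8 | methyl (2E,6R,7S)-2-bromo-7-ethynyl-6,7-dimethylnona-2,8-dienoate | Br/C(C(=O)OC)=C/CC[C@@H](C)[C@](C#C)(C)C=C
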